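## Analysis of the target

Broussonol A (21) is a flavonol: benzene ring A is fused to the 3-hydroxy-4-pyranone ring C, and C2 carries aryl ring B. Ring B is fused through O4' and C5' to a 2,2-dimethyl-2H-pyran (ring D) and keeps a free hydroxyl at C3'. Ring A carries hydroxyls at C5 and C7, and C8 bears a 1,1-dimethylallyl (reverse prenyl) group whose quaternary carbon is bonded directly to the arene. There is no stereocentre and no stereogenic double bond, so the synthesis is purely a problem of constitution: which oxygen is alkylated and which aromatic carbon receives carbon. The sensitive groups are the electron-rich 3-hydroxypyranone (oxidised by air in base), the acid-labile chromene double bond of ring D, and the 7-hydroxyl next to the reverse prenyl group, which can add to the alkene or let the side chain isomerise under acid or prolonged heat. The hard points are the quaternary carbon at the crowded C8 while C6 is also unsubstituted, and the differentiation of five oxygens. The strategy rests on two bonds that each lie ortho to an ether oxygen: C8–C(quaternary) next to O7 on ring A, and C5'–C4'' of ring D next to O4' on ring B. Each is the retron of an aryl ether [3,3] shift, so both side chains can be brought in as O-alkyl groups and moved to carbon by heat alone.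

## Retrosynthetic reasoning

**21 from 20.** The last operation only cleaves three O–CH2 acetal bonds (O3, O5, O3'). Methoxymethyl ethers are chosen because they survive hydroxide, alkaline peroxide and a hot amine solvent, and leave under dilute acid. O7 needs no protecting group, because the key step itself frees that hydroxyl.

**20 from 13 (key disconnection).** The C8–C(quaternary) bond and the C5'–C4'' bond are cut, and each side chain is reconnected to the neighbouring oxygen: a prenyl ether on O7 and a 1,1-dimethylpropargyl ether on O4'. A cut elsewhere would not do: electrophilic prenylation attacks through the primary end of the allyl cation and cannot make the quaternary centre, and ring D would need a separate annulation. The gain is that 13 is an isomer of 20 and carries only O-alkyl groups. Forward, ring B must undergo a propargyl [3,3] shift to C5', followed by hydrogen shift and oxa-6π closure of ring D. Ring A must undergo an allyl [3,3] shift to C8 and not to C6, and the freed 7-hydroxyl must be capped before it can react with the new side chain. The propargylic ether is expected to rearrange at the lower temperature, so the heating is staged in one flask and the silylating trap is added only after ring D is closed.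

**13 from 12 from 10.** The O3 acetal is removed, then ring C is opened at O1–C2 and the C3–O bond is cut, which leads to the 2'-hydroxychalcone 10. Forward, an Algar–Flynn–Oyamada oxidative cyclisation makes both bonds at once, so the ketone partner needs no oxygen at its methyl group. The MOM ether on the second ortho oxygen of 10 ensures that only one phenol can cyclise, and later crowds C6 in the key step.

**10 from 8 and 4.** The Cα=Cβ bond is cut. This aldol disconnection is convergent and divides the molecule into two arenes of similar size, each carrying one migrating ether and one MOM group.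

**8 from 7 from 5 and 6; 4 from 3 from 1 and 2.** All that remains are O–C bonds, cut in the reverse order of phenol acidity. In 5 the para hydroxyl is alkylated first by 6, then one of the two equivalent chelated hydroxyls is protected. In 1 the hydroxyl para to the formyl group is alkylated first by 2, then the remaining one is protected.

## Alternatives that were turned down

**Alternative 1:** Ring A is dissected into 3-ethoxycyclobut-2-en-1-one A2 and the siloxyalkyne A3, which already carries the 1,1-dimethylallyl group. Forward, heating opens A2 to a vinylketene; [2+2] addition of A3, four-electron ring opening and six-electron closure (Danheiser benzannulation) give phenol A1. The future C8–C8a and C6–C7 bonds are new, and O1, O7 and O5 arrive as a free hydroxyl, a silyl ether and an ethyl ether.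
- For: the position of the quaternary carbon is fixed by the alkyne, so there is no C6/C8 question and no free ortho-phenol at high temperature. On this point it is stronger than the chosen route.
- Against: A3 is not commercial and needs ynolate chemistry on a hindered ester and handling of a hydrolytically fragile ynol ether. The tertiary group on the nucleophilic alkyne carbon slows the ketene cycloaddition. A1 is only ring A, so acylation at the future C4a, ring C, ring B and ring D all remain. The O5 ethyl ether would need a Lewis-acidic dealkylation next to a chromene and a reverse prenyl group.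
- Comparison: the step count would be at least double. The chosen strategy accepts an uncertain C8/C6 selectivity in return for a precursor made by routine steps from two commodity arenes and one isomerisation that moves both side chains.

**Alternative 2:** The disconnection is O1–C8a. Ring C comes from the 2-alkoxy-1,3-diketone A5, whose 2,4,6-trifluorophenyl ketone offers an ortho fluoride. Forward, a carbonate base in a dipolar aprotic solvent forms the enolate, whose oxygen displaces fluoride by intramolecular SNAr to give the difluoroflavonol ether A4.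
- For: the ring closure cannot give an aurone and needs no oxidant, because the C3 oxygen is in A5 from the start. On this point it is stronger than the peroxide cyclisation used here. Ring D is already in place.
- Against: A4 has fluorine where the target has O5 and O7, and hydrogen at C8. Two further SNAr reactions with oxygen nucleophiles are needed and must be told apart, and the first alkoxide deactivates the ring toward the second. C8 must then still be alkylated, realistically by the same 7-O-prenyl shift.
- Comparison: the regiochemical risk of the chosen key step is not removed but postponed to the end of a longer sequence. The chosen route has all ring-A oxygens in 5 from the first step.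

**Alternative 3:** Ring B itself is disconnected at C1'–C2' and C5'–C6'. The pieces are the pyrano-fused 2-pyranone A7 (diene, with ring D) and the 2-ethynylchromone A8 (dienophile, rings A and C with the reverse prenyl group). Forward, [4+2] cycloaddition and retro-[4+2] decarboxylation of the bridged lactone give tetra-O-MOM Broussonol A, A6.
- For: it is the most convergent plan, A6 is one deprotection from 21, and no free phenol is exposed to heat. Its convergence is better than that of the chosen route.
- Against: the orientation of the cycloaddition is not secured. The acceptor A8 is most electrophilic at its terminal alkyne carbon, and the nucleophilic diene terminus of A7 is C7. That pairing places the chromone beside the ring fusion, and only steric effects favour the wanted isomer. Pyranone–alkyne cycloadditions need temperatures at which A8 may polymerise. A7 and A8 are each multi-step targets, and the reverse prenyl group of A8 must still come from an O-to-C shift.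
- Comparison: the total sequence is longer. In the chosen route the ring-B regiochemistry is fixed by constitution, since only C5' is free; here it becomes an open question.

Key step: step 8

Remark on the chemistry: 21 is achiral; the stereocentres of the transient species 9, 11 and 18 are racemic and are erased on the way, so the only geometric element to secure is the E double bond of 10.

## Route

Step 1
Reactants: 1 3,4-dihydroxybenzaldehyde; 2 3-chloro-3-methylbut-1-yne
Product: 3 3-hydroxy-4-[(2-methylbut-3-yn-2-yl)oxy]benzaldehyde
Conditions: K2CO3 (1.1 equiv), KI, CuI (cat.), DMF, 60 °C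
Reagents that add atoms: none
Why: The hydroxyl para to the formyl group is far more acidic than its neighbour, so one equivalent of carbonate gives the 4-phenoxide, which captures the allenylidene-type electrophile formed from the tertiary propargylic chloride (elimination–addition O-propargylation of a phenol). The hindered, less acidic 3-hydroxyl should stay free.

Step 2
Reactants: 3 3-hydroxy-4-[(2-methylbut-3-yn-2-yl)oxy]benzaldehyde
Product: 4 3-(methoxymethoxy)-4-[(2-methylbut-3-yn-2-yl)oxy]benzaldehyde
Conditions: MOMCl, iPr2NEt, CH2Cl2, 0 °C to rt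
Reagents that add atoms: chloromethyl methyl ether (MOMCl), COCCl
Why: O-alkylation of the remaining phenol by an α-chloro ether (MOM protection); the aldehyde and the propargyl ether are inert to these conditions.

Step 3
Reactants: 5 2,4,6-trihydroxyacetophenone; 6 prenyl bromide (1-bromo-3-methylbut-2-ene)
Product: 7 1-[2,6-dihydroxy-4-(3-methylbut-2-enyloxy)phenyl]ethanone
Conditions: 6 (1.0 equiv, slow addition), K2CO3 (1.0 equiv), acetone, reflux
Reagents that add atoms: none
Why: Williamson etherification; the para hydroxyl is the most acidic and takes no part in the hydrogen bond to the acetyl carbonyl, so with one equivalent of mild base and bromide it should be alkylated first.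

Step 4
Reactants: 7 1-[2,6-dihydroxy-4-(3-methylbut-2-enyloxy)phenyl]ethanone
Product: 8 1-[2-hydroxy-6-(methoxymethoxy)-4-(3-methylbut-2-enyloxy)phenyl]ethanone
Conditions: MOMCl (1.2 equiv), iPr2NEt, CH2Cl2, 0 °C to rt
Reagents that add atoms: chloromethyl methyl ether (MOMCl), COCCl
Why: MOM protection; the two ortho hydroxyls are equivalent, and once one is etherified the other is held in a strong hydrogen bond to the carbonyl and should resist a second alkylation.

Step 5
Reactants: 8 1-[2-hydroxy-6-(methoxymethoxy)-4-(3-methylbut-2-enyloxy)phenyl]ethanone; 4 3-(methoxymethoxy)-4-[(2-methylbut-3-yn-2-yl)oxy]benzaldehyde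
Product: 10 (E)-1-[2-hydroxy-6-(methoxymethoxy)-4-(3-methylbut-2-enyloxy)phenyl]-3-[3-(methoxymethoxy)-4-(2-methylbut-3-yn-2-yloxy)phenyl]prop-2-en-1-one, via aldol adduct 9 (not isolated)
Conditions: KOH, EtOH–H2O, 0 °C to rt, argon
Reagents that add atoms: none
Why: Claisen–Schmidt condensation: the methyl ketone enolate adds to the non-enolisable aldehyde and E1cB dehydration of 9 gives the conjugated enone, whose E geometry is the thermodynamic one. MOM ethers, the prenyl ether and the terminal alkyne tolerate hydroxide.

Step 6
Reactants: 10 (E)-1-[2-hydroxy-6-(methoxymethoxy)-4-(3-methylbut-2-enyloxy)phenyl]-3-[3-(methoxymethoxy)-4-(2-methylbut-3-yn-2-yloxy)phenyl]prop-2-en-1-one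
Product: 12 3-hydroxy-5-(methoxymethoxy)-2-[3-(methoxymethoxy)-4-(2-methylbut-3-yn-2-yloxy)phenyl]-7-(3-methylbut-2-enyloxy)-4H-chromen-4-one, via trans-dihydroflavonol 11 (not isolated)
Conditions: H2O2 (30% aq.), NaOH (aq.), MeOH–THF, 0 °C to rt
Reagents that add atoms: hydrogen peroxide, OO
Why: Algar–Flynn–Oyamada reaction: the phenoxide closes ring C at the β-carbon while peroxide oxygenates C3, and the excess oxidant dehydrogenates 11 to the flavonol. The isolated prenyl alkene and the alkyne are not electrophilic and should not be touched by hydroperoxide anion; the low temperature is meant to hold back the aurone channel that an ortho alkoxy group opens.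

Step 7
Reactants: 12 3-hydroxy-5-(methoxymethoxy)-2-[3-(methoxymethoxy)-4-(2-methylbut-3-yn-2-yloxy)phenyl]-7-(3-methylbut-2-enyloxy)-4H-chromen-4-one
Product: 13 3,5-bis(methoxymethoxy)-2-[3-(methoxymethoxy)-4-(2-methylbut-3-yn-2-yloxy)phenyl]-7-(3-methylbut-2-enyloxy)-4H-chromen-4-one
Conditions: MOMCl, iPr2NEt, CH2Cl2, 0 °C to rt
Reagents that add atoms: chloromethyl methyl ether (MOMCl), COCCl
Why: The 3-hydroxyl is an acidic enol and is alkylated readily despite its hydrogen bond to the C4 carbonyl (MOM protection); it is the only free hydroxyl in 12.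

Step 8
Reactants: 13 3,5-bis(methoxymethoxy)-2-[3-(methoxymethoxy)-4-(2-methylbut-3-yn-2-yloxy)phenyl]-7-(3-methylbut-2-enyloxy)-4H-chromen-4-one
Product: 20 7-hydroxy-3,5-bis(methoxymethoxy)-2-[8-(methoxymethoxy)-2,2-dimethyl-2H-chromen-6-yl]-8-(2-methylbut-3-en-2-yl)-4H-chromen-4-one (3,5,3'-tris-O-MOM Broussonol A), via allenyl dienone 14 (not isolated), via ortho-allenylphenol 15 (not isolated), via vinyl ortho-quinone methide 16 (not isolated), via 7-O-prenyl chromene 17 (not isolated), via ring-A dienone 18 (not isolated), via 7-O-trimethylsilyl ether 19 (not isolated)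
Conditions: PhNEt2 (degassed), about 150–160 °C; then N,O-bis(trimethylsilyl)acetamide, about 200 °C; then K2CO3, MeOH, rt
Reagents that add atoms: none
Why: In the first stage the 4'-O-(1,1-dimethylpropargyl) ether should undergo an aromatic propargyl Claisen [3,3] shift to C5', the only free ortho position of ring B because C3' carries a MOM ether, giving 14 with the new C5'–C4'' bond. Amine-assisted enolisation to 15, a 1,5-hydrogen shift from the phenolic O–H to the central allene carbon (16, diene terminus cis to the carbonyl) and a thermally allowed disrotatory oxa-6π electrocyclisation then close pyran ring D through O4'–C2'' to give 17, as in the standard thermal chromene synthesis from aryl 1,1-dimethylpropargyl ethers. Because the gem-dimethyl propargylic ether is expected to rearrange at a lower temperature than the prenyl ether, ring D is closed before the silylating agent is added, so that phenol 15 cannot be capped before its hydrogen shift. At about 200 °C the 7-O-prenyl ether should then undergo the aromatic Claisen [3,3] shift through a chair-like transition state to C8, giving 18 with the new bond from C8 to the quaternary carbon, and tautomerisation frees the 7-hydroxyl, as known for 7-prenyloxyflavones. The silylating agent converts this phenol into 19, which shuts off the ene-type abnormal Claisen isomerisation and the addition of the phenol to the alkene, and methanolysis on work-up returns 20. The selectivity that must be secured is C8 against C6: the para position C4a is blocked, the C7–C8 bond of the benzopyranone has the higher double-bond character, and the 5-O-MOM group, turned toward C6 by the peri carbonyl, crowds that site. No stereocentre is created, since C8 of 18 becomes trigonal again, and the whole step is an isomerisation of 13.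

Step 9
Reactants: 20 7-hydroxy-3,5-bis(methoxymethoxy)-2-[8-(methoxymethoxy)-2,2-dimethyl-2H-chromen-6-yl]-8-(2-methylbut-3-en-2-yl)-4H-chromen-4-one
Product: 21 Broussonol A, 3,5,7-trihydroxy-2-(8-hydroxy-2,2-dimethyl-2H-chromen-6-yl)-8-(2-methylbut-3-en-2-yl)-4H-chromen-4-one
Conditions: HCl (about 1 M), MeOH–THF, rt to 40 °C, argon
Reagents that add atoms: none
Why: Acid-catalysed transacetalisation transfers the three MOM groups to methanol; the 5-O acetal (peri to the carbonyl) and the 3-O enol acetal are the most labile and the 3'-O acetal sets the reaction time. Dilute acid and low temperature are chosen so that the 7-hydroxyl does not add to the monosubstituted alkene and the chromene is spared.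

## Compound list

1 | 3,4-dihydroxybenzaldehyde | O=Cc1ccc(O)c(O)c1 | starting material
2 | 3-chloro-3-methylbut-1-yne | C#CC(C)(C)Cl | starting material
3 | 3-hydroxy-4-[(2-methylbut-3-yn-2-yl)oxy]benzaldehyde | O=Cc1ccc(OC(C)(C)C#C)c(O)c1 | intermediate
4 | 3-(methoxymethoxy)-4-[(2-methylbut-3-yn-2-yl)oxy]benzaldehyde | O=Cc1ccc(OC(C)(C)C#C)c(OCOC)c1 | intermediate
5 | 2,4,6-trihydroxyacetophenone | CC(=O)c1c(O)cc(O)cc1O | starting material
6 | prenyl bromide (1-bromo-3-methylbut-2-ene) | CC(C)=CCBr | starting material
7 | 1-[2,6-dihydroxy-4-(3-methylbut-2-enyloxy)phenyl]ethanone | CC(=O)c1c(O)cc(OCC=C(C)C)cc1O | intermediate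
8 | 1-[2-hydroxy-6-(methoxymethoxy)-4-(3-methylbut-2-enyloxy)phenyl]ethanone | CC(=O)c1c(O)cc(OCC=C(C)C)cc1OCOC | intermediate
9 | aldol adduct, racemic 3-hydroxy-1-[2-hydroxy-6-(methoxymethoxy)-4-(3-methylbut-2-enyloxy)phenyl]-3-[3-(methoxymethoxy)-4-(2-methylbut-3-yn-2-yloxy)phenyl]propan-1-one | O=C(CC(O)c1ccc(OC(C)(C)C#C)c(OCOC)c1)c1c(O)cc(OCC=C(C)C)cc1OCOC | intermediate (not isolated)
10 | (E)-1-[2-hydroxy-6-(methoxymethoxy)-4-(3-methylbut-2-enyloxy)phenyl]-3-[3-(methoxymethoxy)-4-(2-methylbut-3-yn-2-yloxy)phenyl]prop-2-en-1-one | O=C(/C=C/c1ccc(OC(C)(C)C#C)c(OCOC)c1)c1c(O)cc(OCC=C(C)C)cc1OCOC | intermediate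
11 | trans-3-hydroxy-5-(methoxymethoxy)-2-[3-(methoxymethoxy)-4-(2-methylbut-3-yn-2-yloxy)phenyl]-7-(3-methylbut-2-enyloxy)chroman-4-one (racemic; 2R,3R enantiomer drawn) | C#CC(C)(C)Oc1ccc(cc1OCOC)[C@H]1Oc2cc(OCC=C(C)C)cc(OCOC)c2C(=O)[C@@H]1O | intermediate (not isolated)
12 | 3-hydroxy-5-(methoxymethoxy)-2-[3-(methoxymethoxy)-4-(2-methylbut-3-yn-2-yloxy)phenyl]-7-(3-methylbut-2-enyloxy)-4H-chromen-4-one | CC(C)=CCOc1cc(OCOC)c2c(=O)c(O)c(-c3ccc(OC(C)(C)C#C)c(OCOC)c3)oc2c1 | intermediate
13 | 3,5-bis(methoxymethoxy)-2-[3-(methoxymethoxy)-4-(2-methylbut-3-yn-2-yloxy)phenyl]-7-(3-methylbut-2-enyloxy)-4H-chromen-4-one | CC(C)=CCOc1cc(OCOC)c2c(=O)c(OCOC)c(-c3ccc(OC(C)(C)C#C)c(OCOC)c3)oc2c1 | intermediate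
14 | ring-B allenyl dienone: the flavonol core of 13 bearing at C2 a 3-(methoxymethoxy)-5-(3-methylbuta-1,2-dienyl)-4-oxocyclohexa-1,5-dienyl ring (racemic) | CC(C)=CCOc1cc(OCOC)c2c(=O)c(OCOC)c(C3=CC(C=C=C(C)C)C(=O)C(OCOC)=C3)oc2c1 | intermediate (not isolated)
15 | 2-[4-hydroxy-3-(methoxymethoxy)-5-(3-methylbuta-1,2-dienyl)phenyl]-3,5-bis(methoxymethoxy)-7-(3-methylbut-2-enyloxy)-4H-chromen-4-one | CC(C)=CCOc1cc(OCOC)c2c(=O)c(OCOC)c(-c3cc(OCOC)c(O)c(C=C=C(C)C)c3)oc2c1 | intermediate (not isolated)
16 | vinyl ortho-quinone methide: the flavonol core of 13 bearing at C2 a 3-(methoxymethoxy)-5-(3-methylbut-2-enylidene)-4-oxocyclohexa-1,2-dienyl-type ring, exocyclic double bond with the butenyl chain cis to the carbonyl | CC(C)=CCOc1cc(OCOC)c2c(=O)c(OCOC)c(C3=C/C(=C/C=C(C)C)C(=O)C(OCOC)=C3)oc2c1 | intermediate (not isolated)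
17 | 3,5-bis(methoxymethoxy)-2-[8-(methoxymethoxy)-2,2-dimethyl-2H-chromen-6-yl]-7-(3-methylbut-2-enyloxy)-4H-chromen-4-one | CC(C)=CCOc1cc(OCOC)c2c(=O)c(OCOC)c(-c3cc(OCOC)c4c(c3)C=CC(C)(C)O4)oc2c1 | intermediate (not isolated)
18 | ring-A dienone: 3,5-bis(methoxymethoxy)-2-[8-(methoxymethoxy)-2,2-dimethyl-2H-chromen-6-yl]-8-(2-methylbut-3-en-2-yl)-8H-chromene-4,7-dione (racemic) | C=CC(C)(C)C1C(=O)C=C(OCOC)C2=C1OC(-c3cc(OCOC)c4c(c3)C=CC(C)(C)O4)=C(OCOC)C2=O | intermediate (not isolated)
19 | 3,5-bis(methoxymethoxy)-2-[8-(methoxymethoxy)-2,2-dimethyl-2H-chromen-6-yl]-8-(2-methylbut-3-en-2-yl)-7-(trimethylsilyloxy)-4H-chromen-4-one | C=CC(C)(C)c1c(O[Si](C)(C)C)cc(OCOC)c2c(=O)c(OCOC)c(-c3cc(OCOC)c4c(c3)C=CC(C)(C)O4)oc12 | intermediate (not isolated)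
20 | 7-hydroxy-3,5-bis(methoxymethoxy)-2-[8-(methoxymethoxy)-2,2-dimethyl-2H-chromen-6-yl]-8-(2-methylbut-3-en-2-yl)-4H-chromen-4-one (3,5,3'-tris-O-MOM Broussonol A) | C=CC(C)(C)c1c(O)cc(OCOC)c2c(=O)c(OCOC)c(-c3cc(OCOC)c4c(c3)C=CC(C)(C)O4)oc12 | intermediate
21 | Broussonol A, 3,5,7-trihydroxy-2-(8-hydroxy-2,2-dimethyl-2H-chromen-6-yl)-8-(2-methylbut-3-en-2-yl)-4H-chromen-4-one | C=CC(C)(C)c1c(O)cc(O)c2c(=O)c(O)c(-c3cc(O)c4c(c3)C=CC(C)(C)O4)oc12 | target

## Step count and least certain steps

Total: 9 steps. Longest linear sequence: 7 steps (steps 1, 2, 5, 6, 7, 8, 9 from 1; equally steps 3, 4, 5, 6, 7, 8, 9 from 5).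

**Step 8 (key step).**
- Risk: the most likely failure is migration of the prenyl group to C6 in competition with C8. No constitutional block separates the two ortho sites; only bond order and the crowding by the 5-O-MOM group distinguish them.
- Further risks: loss of the prenyl group by fragmentation of the ether at 200 °C, and incomplete closure of ring D if the silylating agent is present before the hydrogen shift of 15.
- Fallback: it moves both pericyclic events to the fragments and sets out from 7 and 4.
  - Heating the symmetrical ether 7 in PhNEt2 with the silylating agent, followed by methanolysis, should give 1-[2,4,6-trihydroxy-3-(2-methylbut-3-en-2-yl)phenyl]ethanone F1. Both ortho positions of 7 are equivalent, so no regiochemistry arises.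
  - Two equivalents of MOMCl with iPr2NEt should etherify the para hydroxyl and the less hindered ortho hydroxyl, giving 1-[2-hydroxy-4,6-bis(methoxymethoxy)-3-(2-methylbut-3-en-2-yl)phenyl]ethanone F2. The free hydroxyl next to the tertiary group later becomes O1, which places the side chain at C8.
  - Heating 4 alone in PhNEt2 should give 8-(methoxymethoxy)-2,2-dimethyl-2H-chromene-6-carbaldehyde F3, since only one ortho site is free.
  - Claisen–Schmidt condensation of F2 with F3 should give (E)-1-[2-hydroxy-4,6-bis(methoxymethoxy)-3-(2-methylbut-3-en-2-yl)phenyl]-3-[8-(methoxymethoxy)-2,2-dimethyl-2H-chromen-6-yl]prop-2-en-1-one F4.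
  - Algar–Flynn–Oyamada cyclisation should give 3-hydroxy-5,7-bis(methoxymethoxy)-2-[8-(methoxymethoxy)-2,2-dimethyl-2H-chromen-6-yl]-8-(2-methylbut-3-en-2-yl)-4H-chromen-4-one F5.
  - Acidic methanolysis as in step 9 brings the sequence back to the route at 21.

**Step 6.**
- Risk: five-membered ring closure to the aurone competes with six-membered closure. The ortho MOM ether twists the enone out of the plane of ring A and favours attack of the phenoxide at the α-carbon of the epoxidised chalcone.
- Fallback: it separates ring closure from oxygenation and sets out from 10.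
  - NaOAc in refluxing EtOH should close ring C by oxa-Michael addition to racemic 5-(methoxymethoxy)-2-[3-(methoxymethoxy)-4-(2-methylbut-3-yn-2-yloxy)phenyl]-7-(3-methylbut-2-enyloxy)chroman-4-one F6.
  - The ketone enolate (LiN(SiMe3)2, THF, −78 °C) is then hydroxylated with 2-(phenylsulfonyl)-3-phenyloxaziridine to give 11, which is now isolated.
  - Dess–Martin oxidation of the C3 carbinol gives the 3,4-dione, the keto tautomer of 12, so the route is rejoined at 12.

**Step 9.**
- Risk: acid-promoted addition of the 7-hydroxyl to the neighbouring vinyl group, hydration or oligomerisation of the chromene, or incomplete cleavage of the 3'-O acetal under conditions mild enough to avoid both.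
- Fallback: it masks the nucleophile and avoids protic acid, setting out from 20.
  - Acetylation (Ac2O, pyridine, 4-dimethylaminopyridine) should give 7-acetoxy-3,5-bis(methoxymethoxy)-2-[8-(methoxymethoxy)-2,2-dimethyl-2H-chromen-6-yl]-8-(2-methylbut-3-en-2-yl)-4H-chromen-4-one F7.
  - Thiol-mediated acetal exchange (ZnBr2, n-PrSH, CH2Cl2, 0 °C) should remove the three MOM groups and give 7-acetoxy-3,5-dihydroxy-2-(8-hydroxy-2,2-dimethyl-2H-chromen-6-yl)-8-(2-methylbut-3-en-2-yl)-4H-chromen-4-one F8.
  - Brief methanolysis of the acetate (K2CO3, MeOH, 0 °C, argon) returns to the route at 21.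

**Step 1.**
- Risk: alkylation of both hydroxyls or of O3, and interference of the catechol with the copper catalyst by chelation or oxidation. The tertiary chloride reacts by elimination–addition and needs more base than a simple displacement.
- Fallback: it sets out from 1 and uses a temporary group on O4.
  - Allyl bromide with NaHCO3 and NaI in DMF should give 4-(allyloxy)-3-hydroxybenzaldehyde F9.
  - MOMCl with iPr2NEt should give 4-(allyloxy)-3-(methoxymethoxy)benzaldehyde F10.
  - Deallylation with Pd(PPh3)4 (cat.) and morpholine should give 4-hydroxy-3-(methoxymethoxy)benzaldehyde F11.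
  - This single phenol is propargylated with 2 (1,8-diazabicyclo[5.4.0]undec-7-ene, CuCl2 cat., MeCN, 0 °C), which comes back to the route at 4.

**Step 3.**
- Risk: C-prenylation of the phloroglucinol nucleus and over-alkylation, because the phenoxide of 5 is an ambident nucleophile.
- Fallback: it sets out from 5 and activates the alcohol instead of forming a phenoxide. Mitsunobu etherification with 3-methylbut-2-en-1-ol (PPh3, diisopropyl azodicarboxylate, THF, 0 °C) should engage only the most acidic, non-chelated para hydroxyl and comes back to the route at 7. It makes no new compound (F0).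

## Further compounds

F1 | step 8 | 1-[2,4,6-trihydroxy-3-(2-methylbut-3-en-2-yl)phenyl]ethanone | CC(=O)c1c(O)cc(O)c(C(C)(C)C=C)c1O
F2 | step 8 | 1-[2-hydroxy-4,6-bis(methoxymethoxy)-3-(2-methylbut-3-en-2-yl)phenyl]ethanone | CC(=O)c1c(OCOC)cc(OCOC)c(C(C)(C)C=C)c1O
F3 | step 8 | 8-(methoxymethoxy)-2,2-dimethyl-2H-chromene-6-carbaldehyde | O=Cc1cc(OCOC)c2c(c1)C=CC(C)(C)O2
F4 | step 8 | (E)-1-[2-hydroxy-4,6-bis(methoxymethoxy)-3-(2-methylbut-3-en-2-yl)phenyl]-3-[8-(methoxymethoxy)-2,2-dimethyl-2H-chromen-6-yl]prop-2-en-1-one | O=C(/C=C/c1cc(OCOC)c2c(c1)C=CC(C)(C)O2)c1c(OCOC)cc(OCOC)c(C(C)(C)C=C)c1O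
F5 | step 8 | 3-hydroxy-5,7-bis(methoxymethoxy)-2-[8-(methoxymethoxy)-2,2-dimethyl-2H-chromen-6-yl]-8-(2-methylbut-3-en-2-yl)-4H-chromen-4-one | C=CC(C)(C)c1c(OCOC)cc(OCOC)c2c(=O)c(O)c(-c3cc(OCOC)c4c(c3)C=CC(C)(C)O4)oc12
F6 | step 6 | racemic 5-(methoxymethoxy)-2-[3-(methoxymethoxy)-4-(2-methylbut-3-yn-2-yloxy)phenyl]-7-(3-methylbut-2-enyloxy)chroman-4-one | C#CC(C)(C)Oc1ccc(cc1OCOC)C1CC(=O)c2c(OCOC)cc(OCC=C(C)C)cc2O1
F7 | step 9 | 7-acetoxy-3,5-bis(methoxymethoxy)-2-[8-(methoxymethoxy)-2,2-dimethyl-2H-chromen-6-yl]-8-(2-methylbut-3-en-2-yl)-4H-chromen-4-one | C=CC(C)(C)c1c(OC(C)=O)cc(OCOC)c2c(=O)c(OCOC)c(-c3cc(OCOC)c4c(c3)C=CC(C)(C)O4)oc12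
F8 | step 9 | 7-acetoxy-3,5-dihydroxy-2-(8-hydroxy-2,2-dimethyl-2H-chromen-6-yl)-8-(2-methylbut-3-en-2-yl)-4H-chromen-4-one | C=CC(C)(C)c1c(OC(C)=O)cc(O)c2c(=O)c(O)c(-c3cc(O)c4c(c3)C=CC(C)(C)O4)oc12
F9 | step 1 | 4-(allyloxy)-3-hydroxybenzaldehyde | C=CCOc1ccc(C=O)cc1O
F10 | step 1 | 4-(allyloxy)-3-(methoxymethoxy)benzaldehyde | C=CCOc1ccc(C=O)cc1OCOC
F11 | step 1 | 4-hydroxy-3-(methoxymethoxy)benzaldehyde | O=Cc1ccc(O)c(OCOC)c1
F0 | step 3 | none | none
A1 | alternative 1 | 5-ethoxy-2-(2-methylbut-3-en-2-yl)-3-(triisopropylsilyloxy)phenol | C=CC(C)(C)c1c(O)cc(OCC)cc1O[Si](C(C)C)(C(C)C)C(C)C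
A2 | alternative 1 | 3-ethoxycyclobut-2-en-1-one | CCOC1=CC(=O)C1
A3 | alternative 1 | (3,3-dimethylpent-4-en-1-yn-1-yloxy)triisopropylsilane | C=CC(C)(C)C#CO[Si](C(C)C)(C(C)C)C(C)C
A4 | alternative 2 | 5,7-difluoro-3-(methoxymethoxy)-2-[8-(methoxymethoxy)-2,2-dimethyl-2H-chromen-6-yl]-4H-chromen-4-one | Fc1cc(F)c2c(=O)c(OCOC)c(-c3cc(OCOC)c4c(c3)C=CC(C)(C)O4)oc2c1
A5 | alternative 2 | 2-(methoxymethoxy)-1-[8-(methoxymethoxy)-2,2-dimethyl-2H-chromen-6-yl]-3-(2,4,6-trifluorophenyl)propane-1,3-dione | COCOC(C(=O)c1c(F)cc(F)cc1F)C(=O)c1cc(OCOC)c2c(c1)C=CC(C)(C)O2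
A6 | alternative 3 | tetra-O-MOM Broussonol A, 3,5,7-tris(methoxymethoxy)-2-[8-(methoxymethoxy)-2,2-dimethyl-2H-chromen-6-yl]-8-(2-methylbut-3-en-2-yl)-4H-chromen-4-one | C=CC(C)(C)c1c(OCOC)cc(OCOC)c2c(=O)c(OCOC)c(-c3cc(OCOC)c4c(c3)C=CC(C)(C)O4)oc12
A7 | alternative 3 | 8-(methoxymethoxy)-2,2-dimethyl-2H,6H-pyrano[3,2-b]pyran-6-one | O=C1C=C(OCOC)C2=C(O1)C=CC(C)(C)O2
A8 | alternative 3 | 2-ethynyl-3,5,7-tris(methoxymethoxy)-8-(2-methylbut-3-en-2-yl)-4H-chromen-4-one | C#Cc1oc2c(C(C)(C)C=C)c(OCOC)cc(OCOC)c2c(=O)c1OCOC
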